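The target is made from the electrophile, so I asked how much electrophile had reacted after 5.0 min in the new flasks.

| setting | birch | ash | alder | noon | dusk | spring |
|---|---|---|---|---|---|---|
| electrophile | 0.044 M | 0.044 M | 0.044 M | 0.044 M | 0.044 M | 0.044 M |
| nucleophile | 0.92 equiv | 2.5 equiv | 4.4 equiv | 1.30 equiv | 5.20 equiv | 2.60 equiv |
| solid base | 2 equiv | 2 equiv | 2 equiv | 2.00 equiv | 2.00 equiv | 2.00 equiv |
| remark | run made earlier | run made earlier | run made earlier |  |  |  |
| time |  |  |  | 5.0 min | 5.0 min | 5.0 min |

| run | time / min | electrophile / % | target / % |
|---|---|---|---|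
| birch | 0.417 | 95.9 | 3.8 |
| birch | 1.33 | 89.6 | 10.2 |
| birch | 2.50 | 82.9 | 15.6 |
| birch | 4.00 | 77.4 | 22.3 |
| birch | 5.00 | 74.3 | 23.9 |
| ash | 0.417 | 91.2 | 8.3 |
| ash | 1.33 | 75.7 | 24.9 |
| ash | 2.50 | 61.0 | 38.9 |
| ash | 4.00 | 48.6 | 45.8 |
| ash | 5.00 | 41.3 | 52.9 |
| alder | 0.417 | 84.8 | 15.4 |
| alder | 1.33 | 61.3 | 38.9 |
| alder | 2.50 | 41.9 | 57.2 |
| alder | 4.00 | 26.5 | 68.7 |
| alder | 5.00 | 20.9 | 70.6 |

(readings scatter by 1 percentage point)

1. part of the electrophile that has reacted at the end, noon
2. part of the electrophile that has reacted at the end, dusk
3. part of the electrophile that has reacted at the end, spring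
4. what raising the equivalents of nucleophile from its lowest to its highest value here does to the part of the electrophile that has reacted (changes below 5 percentage points count as none) (it rises / no change / it falls)

- given per volume of solution although it is solid: solid base
- at the start none of the solid base is in solution

At 5.00 min the electrophile left was 74.3%, 41.3% and 20.9% in birch, ash and alder. I treated each run as a pseudo-first-order decay whose rate constant follows the nucleophile present. Let b be the equivalents charged, x the fraction reacted and m the mean nucleophile level. I took nucleophile as used one for one, so I set m to b − 0.5x and x to 1 − exp(−Dm). Ash gave D = 0.401, where D is the dose per equivalent: run time over the time constant at one equivalent of nucleophile. Birch gave 0.375 and alder 0.391.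

My ceiling held the nucleophile at b. My floor held it at b minus the ceiling. Then I put the ceiling into m and went round twice.

| Flask | Ceiling | Floor | After two rounds | Forecast |
|---|---|---|---|---|
| noon | 40.6% | 30.1% | 36.2% | 36% |
| spring | 64.7% | 54.3% | 60.2% | 60% |
| dusk | 87.6% | 82.3% | 85.2% | 84% |

The forecast gave ranges of 33% to 39%, 57% to 63% and 79% to 88%, and said it rises. It used the integrated law, not my mean level: “The apparent constant sags slightly with time, but this is already absorbed in the 5-minute calibration”. My dusk figure stood 1.2 percentage points above its value.

The flasks gave 35.2% for noon, 59.5% for spring and 85.7% for dusk. The part reacted: it rises, by 50 points from noon to dusk, with the difference in equivalents of nucleophile as the main reason. Each stood above my floor and below my ceiling .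

    nucleophile + acid set free ⇌ protonated nucleophile, settled at all times (K = 5300 M⁻¹)
    acid set free + free base ⇌ salt of the base, settled at all times (K = 2400 M⁻¹)
    free base + target → over-reaction product (k = 0.0809 M⁻¹ s⁻¹)
    solid base ⇌ free base, rate k4*(cs4 - [free base]) while solid is left; crystals form when [free base] > cs4 (solubility = 38.0 mM, k = 0.00148 s⁻¹)
    electrophile + nucleophile → acid set free + target (k = 0.0365 M⁻¹ s⁻¹)
    acid set free → by-product carried off (k = 0.00115 s⁻¹)

Noon reached 35.2% partly through the time given, since 50.0 min brought 80.9%, and partly through the joining of nucleophile and acid set free to protonated nucleophile, without which it reached 40.3%. Noon held 0.0132 M of protonated nucleophile at 5.00 min, a form the dose does not name. Yet noon's own result gives a dose of 0.387, against 0.401 from ash. Two rounds with the ash dose, for a neighbour of spring charged with 1.60 equiv, gave 42.7%, and that flask reached 41.7%.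

The runs are simulated with constants of no real substance; noise was put on by code.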